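**Strategy.** Ring A is cut at C1–C10 and C5–C10. O11, C11, C9, the benzylic quaternary C10 and C20 (the lactone OCH2) of the target are the atoms of a benzofuran-2(3H)-one whose C3 is C10, a carbon that can serve twice as a nucleophile. A bifunctional cinchona squaramide makes this carbon add to both ends of a cross-conjugated vinyl/alkylidene β-keto ester; ring A closes as a spiro cyclohexanone and C10 and C5 are set in one operation. The precursors are 6-isopropyl-5,7-dimethoxybenzofuran-2(3H)-one and methyl 2-(3-silyloxypropylidene)-3-oxopent-4-enoate, which is released by a neutral oxidation just before use.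

Key step: step 10

Remark on numbering: abietane locants are used in the text (ring A = C1–C5 and C10; C18 = methyl on C4; C19 = carbonyl on C4; C20 = carbon on C10; C6–C7 = side chain on C5). The target is (4S,5R,10R).

Assumption: the sense of induction of the squaramide is not predicted here; of the quinine- and quinidine-derived pseudo-enantiomers, the one that gives the (10R) spiro centre is used.

**Route**

Step 1
Reactants: 1 1,3-dimethoxybenzene
Product: 3 2-(2,6-dimethoxyphenyl)propan-2-ol, via 2,6-dimethoxyphenyllithium 2 (not isolated)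
Conditions: n-BuLi, THF, 0 °C → rt; acetone, −78 °C → rt; H2O
Reagents that add atoms: acetone CC(C)=O
Why: Directed ortho-metalation puts lithium on the carbon between the two methoxy groups, and 1,2-addition of this aryllithium to acetone gives the tertiary benzylic alcohol.

Step 2
Reactants: 3 2-(2,6-dimethoxyphenyl)propan-2-ol
Product: 4 2-isopropyl-1,3-dimethoxybenzene
Conditions: Et3SiH, TFA, CH2Cl2, 0 °C → rt
Reagents that add atoms: none
Why: Ionic hydrogenation: TFA ionises the tertiary benzylic alcohol to a cation stabilised by both ortho methoxy groups, and the silane delivers hydride to it.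

Step 3
Reactants: 4 2-isopropyl-1,3-dimethoxybenzene
Product: 6 3-isopropyl-2,4-dimethoxybenzaldehyde, via aryl iminium chloride 5 (not isolated)
Conditions: POCl3, DMF, 0 → 80 °C; then H2O
Reagents that add atoms: N,N-dimethylformamide CN(C)C=O; water O
Why: Vilsmeier–Haack formylation attacks the only kind of ring position that is ortho to one methoxy group and para to the other (the two such positions are equivalent by symmetry), and hydrolysis of the iminium salt gives the aldehyde.

Step 4
Reactants: 6 3-isopropyl-2,4-dimethoxybenzaldehyde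
Product: 8 3-isopropyl-2,4-dimethoxyphenol, via aryl formate 7 (not isolated)
Conditions: mCPBA, CH2Cl2, 0 °C → rt; aq. NaHCO3 wash; then Et3N (cat.), MeOH, rt
Reagents that add atoms: mCPBA O=C(OO)c1cccc(Cl)c1
Why: Baeyer–Villiger (Dakin-type) oxidation: the electron-rich aryl group migrates to oxygen, and the labile aryl formate is methanolysed to the phenol.

Step 5
Reactants: 8 3-isopropyl-2,4-dimethoxyphenol; 9 glyoxylic acid (used as the monohydrate)
Product: 10 2-hydroxy-2-(2-hydroxy-4-isopropyl-3,5-dimethoxyphenyl)acetic acid (racemic)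
Conditions: NaOH, H2O, N2, rt → 40 °C; then HCl to pH 2
Reagents that add atoms: none
Why: Phenoxide hydroxyalkylation (aldol-type aromatic substitution): the para and one ortho position of the phenoxide are blocked, so its only activated carbon attacks the aldehyde of glyoxylate; the new carbinol centre is racemic and is removed in step 6.

Step 6
Reactants: 10 2-hydroxy-2-(2-hydroxy-4-isopropyl-3,5-dimethoxyphenyl)acetic acid
Product: 12 6-isopropyl-5,7-dimethoxybenzofuran-2(3H)-one, via hydroxyarylacetic acid 11 (not isolated)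
Conditions: H2 (4 atm), 10% Pd/C, AcOH, cat. H2SO4, 60 °C; filter; then TsOH (cat.), toluene, reflux (Dean–Stark)
Reagents that add atoms: none
Why: Acid-assisted benzylic hydrogenolysis of the mandelic-type C–OH, followed by acid-catalysed lactonisation of the 2-hydroxyarylacetic acid to the five-membered aryl lactone.

Step 7
Reactants: 13 tert-butyl(but-3-yn-1-yloxy)dimethylsilane
Product: 15 methyl 5-(tert-butyldimethylsilyloxy)pent-2-ynoate, via lithium acetylide 14 (not isolated)
Conditions: n-BuLi, THF, −78 °C; ClCO2Me, −78 → 0 °C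
Reagents that add atoms: methyl chloroformate COC(=O)Cl
Why: Acylation of a lithium acetylide with a chloroformate gives the ynoate; the primary silyl ether is inert.

Step 8
Reactants: 15 methyl 5-(tert-butyldimethylsilyloxy)pent-2-ynoate; 16 acrolein
Product: 18 methyl (Z)-2-(1-hydroxyprop-2-en-1-yl)-5-(tert-butyldimethylsilyloxy)pent-2-enoate (racemic), via α-aluminated enoate 17 (not isolated)
Conditions: DIBAL-H, NMO, THF, 0 °C; then acrolein, 0 °C → rt; aq. Rochelle salt
Reagents that add atoms: none
Why: Vinylalumination: syn hydroalumination of the ynoate gives the α-alumino enoate, which adds 1,2 to the aldehyde; the alkene geometry (Z expected) and the racemic carbinol do not matter, since the carbinol is oxidised in step 9 and both alkene isomers converge in step 10.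

Step 9
Reactants: 18 methyl (Z)-2-(1-hydroxyprop-2-en-1-yl)-5-(tert-butyldimethylsilyloxy)pent-2-enoate
Product: 19 methyl (Z)-2-[3-(tert-butyldimethylsilyloxy)propylidene]-3-oxopent-4-enoate
Conditions: Dess–Martin periodinane, CH2Cl2, 0 °C; cold solution used at once
Reagents that add atoms: none
Why: Dess–Martin oxidation of the doubly allylic alcohol is fast and neutral, so the sensitive dienone is formed without ever meeting an amine or a strong acid before the key step.

Step 10
Reactants: 12 6-isopropyl-5,7-dimethoxybenzofuran-2(3H)-one; 19 methyl (Z)-2-[3-(tert-butyldimethylsilyloxy)propylidene]-3-oxopent-4-enoate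
Product: 21 methyl (1R,2S)-2-[2-(tert-butyldimethylsilyloxy)ethyl]-6'-isopropyl-5',7'-dimethoxy-2',4-dioxo-2'H-spiro[cyclohexane-1,3'-[1]benzofuran]-3-carboxylate (abietane 5S,10R; C4 not defined), via mono-Michael adduct 20 (not isolated)
Conditions: quinine-derived 3,5-bis(trifluoromethyl)phenyl squaramide (10 mol%), CH2Cl2, −20 °C → rt, slow addition of 19 to 12 (slight excess)
Reagents that add atoms: none
Why: The quinuclidine nitrogen deprotonates C3 of 12 while the squaramide NH groups bind the 1,3-dicarbonyl of 19, so that the ion-paired lactone enolate adds first to the unsubstituted vinyl terminus (C1) to give 20, which is enolised again and attacks the alkylidene carbon (C5) to close ring A (C1–C10 and C5–C10 formed). The closest known reaction type is the organocatalytic asymmetric double Michael spiroannulation of oxindoles and benzofuran-2(3H)-ones with divinyl ketones. Ring A closes in the 6-endo-trig mode, the C4=C5 bond lying inside the new six-membered ring. C10 and C5 are both fixed in this ring closure: the catalyst decides which face of the tethered benzofuranone enolate reacts (absolute configuration at C10), and a chair transition state with the flat benzo ring equatorial and the lactone carbonyl axial puts the C6 chain equatorial, trans to the aryl carbon and cis to C20 (relative configuration at C5), while C4 stays an enolisable centre that step 11 defines. The step needs C- and not O-alkylation, one dienone per benzofuranone and convergence of both alkene isomers of 19; the soft lactone enolate, the intramolecular second addition under slow addition of 19, and the fact that both isomers pass through the same planar acceptor carbon secure these.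

Step 11
Reactants: 21 spiro keto ester (see step 10)
Product: 22 methyl (1R,2R,3R)-2-[2-(tert-butyldimethylsilyloxy)ethyl]-6'-isopropyl-5',7'-dimethoxy-3-methyl-2',4-dioxo-2'H-spiro[cyclohexane-1,3'-[1]benzofuran]-3-carboxylate (abietane 4R,5R,10R; CO2Me cis to C20)
Conditions: MeI, K2CO3, acetone, rt
Reagents that add atoms: iodomethane CI
Why: C-Alkylation of the β-keto ester enolate (SN2 on MeI): the β face of C4 is screened by the axial lactone carbonyl on C10 (1,3-diaxial) and by the neighbouring C5 side chain, so the methyl enters from the α face and the ester ends β, cis to C20, as known for angularly substituted 3-oxo-4-carboalkoxy decalins.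

Step 12
Reactants: 22 methylated spiro keto ester (see step 11)
Product: 24 methyl (1R,2R,3R)-2-[2-(tert-butyldimethylsilyloxy)ethyl]-6'-isopropyl-5',7'-dimethoxy-3-methyl-2'-oxo-4-(trifluoromethylsulfonyloxy)-2'H-spiro[cyclohex-4-ene-1,3'-[1]benzofuran]-3-carboxylate (enol triflate at C3 with a C2=C3 double bond), via potassium enolate 23 (not isolated)
Conditions: KHMDS, THF, −78 °C; PhNTf2, −78 → 0 °C; aq. NH4Cl
Reagents that add atoms: N-phenylbis(trifluoromethanesulfonimide) O=S(=O)(N(c1ccccc1)S(=O)(=O)C(F)(F)F)C(F)(F)F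
Why: Enolate O-triflation: C4 is quaternary, so the ketone can enolise only towards C2, and the hindered non-nucleophilic base leaves the aryl lactone and the ester untouched at low temperature.

Step 13
Reactants: 24 enol triflate (see step 12)
Product: 25 methyl (1R,2S,3S)-2-[2-(tert-butyldimethylsilyloxy)ethyl]-6'-isopropyl-5',7'-dimethoxy-3-methyl-2'-oxo-2'H-spiro[cyclohex-4-ene-1,3'-[1]benzofuran]-3-carboxylate (C2=C3 alkene)
Conditions: Pd(OAc)2 (5 mol%), PPh3, Bu3N, HCO2H, DMF, 60 °C
Reagents that add atoms: none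
Why: Palladium-catalysed formate reduction of a vinyl triflate (oxidative addition, formate-to-hydride exchange with loss of CO2, reductive elimination) replaces C–OTf by C–H under nearly neutral conditions.

Step 14
Reactants: 25 spiro alkene (see step 13)
Product: 26 methyl (1R,2S,3S)-2-[2-(tert-butyldimethylsilyloxy)ethyl]-6'-isopropyl-5',7'-dimethoxy-3-methyl-2'-oxo-2'H-spiro[cyclohexane-1,3'-[1]benzofuran]-3-carboxylate (abietane 4S,5S,10R)
Conditions: H2 (1 atm), 10% Pd/C, EtOAc, rt
Reagents that add atoms: none
Why: Heterogeneous hydrogenation of the cis-disubstituted C2=C3 alkene completes the removal of the C3 oxygen; no stereocentre is created, and the aryl lactone, ester and silyl ether are inert under neutral conditions.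

Step 15
Reactants: 26 saturated spiro lactone ester (see step 14)
Product: 28 (1S,5R,9R)-9-[2-(tert-butyldimethylsilyloxy)ethyl]-5-(2-hydroxy-4-isopropyl-3,5-dimethoxyphenyl)-1-methyl-3-oxabicyclo[3.3.1]nonan-2-one (C19,20-lactone with free C11 phenol), via diol ester 27 (not isolated)
Conditions: LiBH4 (1.2 equiv), THF, 0 °C; H2O; then PPTS (cat.), toluene, 80 °C
Reagents that add atoms: none
Why: Chemoselective hydride reduction of the activated aryl ester (phenoxide leaving group) in the presence of the hindered neopentyl-type methyl ester frees the C11 phenol and C20–OH, and the 1,3-diaxial C20–OH and C19 ester then lactonise (transesterification) with loss of methanol.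

Step 16
Reactants: 28 lactone phenol (see step 15)
Product: 29 (1S,5R,9R)-5-[2-(benzyloxy)-4-isopropyl-3,5-dimethoxyphenyl]-9-[2-(tert-butyldimethylsilyloxy)ethyl]-1-methyl-3-oxabicyclo[3.3.1]nonan-2-one
Conditions: BnBr, K2CO3, DMF, rt, Ar
Reagents that add atoms: benzyl bromide BrCc1ccccc1
Why: Williamson etherification of the only acidic OH protects the oxidation-prone para-methoxyphenol before the C7 oxidation.

Step 17
Reactants: 29 benzyl ether (see step 16)
Product: 30 (1S,5R,9R)-5-[2-(benzyloxy)-4-isopropyl-3,5-dimethoxyphenyl]-9-(2-hydroxyethyl)-1-methyl-3-oxabicyclo[3.3.1]nonan-2-one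
Conditions: HF·pyridine, THF, 0 °C → rt
Reagents that add atoms: none
Why: Fluoride-driven desilylation under mildly acidic conditions frees C7–OH without generating an alkoxide that could take over the lactone carbonyl.

Step 18
Reactants: 30 primary alcohol (see step 17)
Product: 32 2-[(1S,5R,9R)-5-[2-(benzyloxy)-4-isopropyl-3,5-dimethoxyphenyl]-1-methyl-2-oxo-3-oxabicyclo[3.3.1]nonan-9-yl]acetic acid, via aldehyde 31 (not isolated)
Conditions: TEMPO (cat.), PhI(OAc)2, MeCN/H2O, rt
Reagents that add atoms: water O
Why: Oxoammonium (TEMPO/hypervalent iodine) oxidation takes the primary alcohol through the aldehyde hydrate to the acid, and the fully O-alkylated arene is not oxidised by the diacetate.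

Step 19
Reactants: 32 carboxylic acid (see step 18)
Product: 34 (4S,5R,10R)-11-benzyloxy-12,14-dimethoxy-7-oxoabieta-8,11,13-trien-19,20-olide, via mixed anhydride 33 (not isolated)
Conditions: TFAA, CH2Cl2, 0 °C → rt
Reagents that add atoms: none
Why: Intramolecular Friedel–Crafts acylation through the mixed anhydride: C8 is the only free ring position and is para to the 12-OMe and ortho to the 14-OMe, and because C6 and C9 are both equatorial on the ring A chair the new six-membered ring B closes trans-fused without touching C5 or C10.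

Step 20
Reactants: 34 protected tetracyclic ketone (see step 19)
Product: 35 (4S,5R,10R)-11,14-dihydroxy-12-methoxy-7-oxoabieta-8,11,13-trien-19,20-olide (target)
Conditions: BCl3, pentamethylbenzene, CH2Cl2, −78 → 0 °C; H2O, Ar
Reagents that add atoms: none
Why: Lewis-acid ether cleavage: BCl3 removes the benzyl group (cation trapped by pentamethylbenzene) and, held in a six-membered chelate between the C7 carbonyl and O14, the methyl peri to the ketone, whereas the 12-OMe has no carbonyl partner and the alkyl lactone is inert at this temperature.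

**Compound list**

1 | 1,3-dimethoxybenzene | COc1cccc(OC)c1 | starting material
2 | 2,6-dimethoxyphenyllithium | [Li]c1c(OC)cccc1OC | intermediate (not isolated)
3 | 2-(2,6-dimethoxyphenyl)propan-2-ol | COc1cccc(OC)c1C(C)(C)O | intermediate
4 | 2-isopropyl-1,3-dimethoxybenzene | COc1cccc(OC)c1C(C)C | intermediate
5 | N-[(3-isopropyl-2,4-dimethoxyphenyl)methylidene]-N-methylmethanaminium chloride | C[N+](C)=Cc1ccc(OC)c(C(C)C)c1OC.[Cl-] | intermediate (not isolated)
6 | 3-isopropyl-2,4-dimethoxybenzaldehyde | COc1ccc(C=O)c(OC)c1C(C)C | intermediate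
7 | 3-isopropyl-2,4-dimethoxyphenyl formate | COc1ccc(OC=O)c(OC)c1C(C)C | intermediate (not isolated)
8 | 3-isopropyl-2,4-dimethoxyphenol | COc1ccc(O)c(OC)c1C(C)C | intermediate
9 | glyoxylic acid | O=CC(=O)O | starting material
10 | 2-hydroxy-2-(2-hydroxy-4-isopropyl-3,5-dimethoxyphenyl)acetic acid (racemic) | COc1cc(C(O)C(=O)O)c(O)c(OC)c1C(C)C | intermediate
11 | (2-hydroxy-4-isopropyl-3,5-dimethoxyphenyl)acetic acid | COc1cc(CC(=O)O)c(O)c(OC)c1C(C)C | intermediate (not isolated)
12 | 6-isopropyl-5,7-dimethoxybenzofuran-2(3H)-one | O=C1Cc2cc(OC)c(C(C)C)c(OC)c2O1 | intermediate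
13 | tert-butyl(but-3-yn-1-yloxy)dimethylsilane | C#CCCO[Si](C)(C)C(C)(C)C | starting material
14 | lithium 4-(tert-butyldimethylsilyloxy)but-1-yn-1-ide | [Li]C#CCCO[Si](C)(C)C(C)(C)C | intermediate (not isolated)
15 | methyl 5-(tert-butyldimethylsilyloxy)pent-2-ynoate | COC(=O)C#CCCO[Si](C)(C)C(C)(C)C | intermediate
16 | acrolein | C=CC=O | starting material
17 | methyl (E)-2-(diisobutylalumanyl)-5-(tert-butyldimethylsilyloxy)pent-2-enoate | COC(=O)/C(=C\CCO[Si](C)(C)C(C)(C)C)[Al](CC(C)C)CC(C)C | intermediate (not isolated)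
18 | methyl (Z)-2-(1-hydroxyprop-2-en-1-yl)-5-(tert-butyldimethylsilyloxy)pent-2-enoate (racemic) | COC(=O)/C(=C\CCO[Si](C)(C)C(C)(C)C)C(O)C=C | intermediate
19 | methyl (Z)-2-[3-(tert-butyldimethylsilyloxy)propylidene]-3-oxopent-4-enoate | COC(=O)/C(=C\CCO[Si](C)(C)C(C)(C)C)C(=O)C=C | intermediate
20 | methyl 2-[3-(tert-butyldimethylsilyloxy)propylidene]-5-(6-isopropyl-5,7-dimethoxy-2-oxo-2,3-dihydrobenzofuran-3-yl)-3-oxopentanoate | COC(=O)C(=CCCO[Si](C)(C)C(C)(C)C)C(=O)CCC1C(=O)Oc2c1cc(OC)c(C(C)C)c2OC | intermediate (not isolated)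
21 | methyl (1R,2S)-2-[2-(tert-butyldimethylsilyloxy)ethyl]-6'-isopropyl-5',7'-dimethoxy-2',4-dioxo-2'H-spiro[cyclohexane-1,3'-[1]benzofuran]-3-carboxylate (abietane 5S,10R; C4 not defined) | COc1c(C(C)C)c(OC)cc2c1OC(=O)[C@@]23CCC(=O)C(C(=O)OC)[C@@H]3CCO[Si](C)(C)C(C)(C)C | intermediate
22 | methyl (1R,2R,3R)-2-[2-(tert-butyldimethylsilyloxy)ethyl]-6'-isopropyl-5',7'-dimethoxy-3-methyl-2',4-dioxo-2'H-spiro[cyclohexane-1,3'-[1]benzofuran]-3-carboxylate | COc1c(C(C)C)c(OC)cc2c1OC(=O)[C@@]23CCC(=O)[C@](C)(C(=O)OC)[C@@H]3CCO[Si](C)(C)C(C)(C)C | intermediate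
23 | potassium enolate of 22 (C2=C3–O−) | COc1c(C(C)C)c(OC)cc2c1OC(=O)[C@@]23CC=C([O-])[C@](C)(C(=O)OC)[C@@H]3CCO[Si](C)(C)C(C)(C)C.[K+] | intermediate (not isolated)
24 | methyl (1R,2R,3R)-2-[2-(tert-butyldimethylsilyloxy)ethyl]-6'-isopropyl-5',7'-dimethoxy-3-methyl-2'-oxo-4-(trifluoromethylsulfonyloxy)-2'H-spiro[cyclohex-4-ene-1,3'-[1]benzofuran]-3-carboxylate | COc1c(C(C)C)c(OC)cc2c1OC(=O)[C@@]23CC=C(OS(=O)(=O)C(F)(F)F)[C@](C)(C(=O)OC)[C@@H]3CCO[Si](C)(C)C(C)(C)C | intermediate
25 | methyl (1R,2S,3S)-2-[2-(tert-butyldimethylsilyloxy)ethyl]-6'-isopropyl-5',7'-dimethoxy-3-methyl-2'-oxo-2'H-spiro[cyclohex-4-ene-1,3'-[1]benzofuran]-3-carboxylate | COc1c(C(C)C)c(OC)cc2c1OC(=O)[C@@]23CC=C[C@](C)(C(=O)OC)[C@@H]3CCO[Si](C)(C)C(C)(C)C | intermediate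
26 | methyl (1R,2S,3S)-2-[2-(tert-butyldimethylsilyloxy)ethyl]-6'-isopropyl-5',7'-dimethoxy-3-methyl-2'-oxo-2'H-spiro[cyclohexane-1,3'-[1]benzofuran]-3-carboxylate | COc1c(C(C)C)c(OC)cc2c1OC(=O)[C@@]23CCC[C@](C)(C(=O)OC)[C@@H]3CCO[Si](C)(C)C(C)(C)C | intermediate
27 | methyl (1S,2R,3R)-2-[2-(tert-butyldimethylsilyloxy)ethyl]-3-(hydroxymethyl)-3-(2-hydroxy-4-isopropyl-3,5-dimethoxyphenyl)-1-methylcyclohexane-1-carboxylate | COc1c(C(C)C)c(OC)cc(c1O)[C@@]1(CO)CCC[C@](C)(C(=O)OC)[C@@H]1CCO[Si](C)(C)C(C)(C)C | intermediate (not isolated)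
28 | (1S,5R,9R)-9-[2-(tert-butyldimethylsilyloxy)ethyl]-5-(2-hydroxy-4-isopropyl-3,5-dimethoxyphenyl)-1-methyl-3-oxabicyclo[3.3.1]nonan-2-one | COc1c(C(C)C)c(OC)cc(c1O)[C@@]12CCC[C@](C)(C(=O)OC2)[C@@H]1CCO[Si](C)(C)C(C)(C)C | intermediate
29 | (1S,5R,9R)-5-[2-(benzyloxy)-4-isopropyl-3,5-dimethoxyphenyl]-9-[2-(tert-butyldimethylsilyloxy)ethyl]-1-methyl-3-oxabicyclo[3.3.1]nonan-2-one | COc1c(C(C)C)c(OC)cc(c1OCc1ccccc1)[C@@]12CCC[C@](C)(C(=O)OC2)[C@@H]1CCO[Si](C)(C)C(C)(C)C | intermediate
30 | (1S,5R,9R)-5-[2-(benzyloxy)-4-isopropyl-3,5-dimethoxyphenyl]-9-(2-hydroxyethyl)-1-methyl-3-oxabicyclo[3.3.1]nonan-2-one | COc1c(C(C)C)c(OC)cc(c1OCc1ccccc1)[C@@]12CCC[C@](C)(C(=O)OC2)[C@@H]1CCO | intermediate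
31 | 2-[(1S,5R,9R)-5-[2-(benzyloxy)-4-isopropyl-3,5-dimethoxyphenyl]-1-methyl-2-oxo-3-oxabicyclo[3.3.1]nonan-9-yl]acetaldehyde | COc1c(C(C)C)c(OC)cc(c1OCc1ccccc1)[C@@]12CCC[C@](C)(C(=O)OC2)[C@@H]1CC=O | intermediate (not isolated)
32 | 2-[(1S,5R,9R)-5-[2-(benzyloxy)-4-isopropyl-3,5-dimethoxyphenyl]-1-methyl-2-oxo-3-oxabicyclo[3.3.1]nonan-9-yl]acetic acid | COc1c(C(C)C)c(OC)cc(c1OCc1ccccc1)[C@@]12CCC[C@](C)(C(=O)OC2)[C@@H]1CC(=O)O | intermediate
33 | mixed anhydride of 32 with trifluoroacetic acid | COc1c(C(C)C)c(OC)cc(c1OCc1ccccc1)[C@@]12CCC[C@](C)(C(=O)OC2)[C@@H]1CC(=O)OC(=O)C(F)(F)F | intermediate (not isolated)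
34 | (4S,5R,10R)-11-benzyloxy-12,14-dimethoxy-7-oxoabieta-8,11,13-trien-19,20-olide | COc1c(OCc4ccccc4)c2c(c(OC)c1C(C)C)C(=O)C[C@@H]1[C@]23CCC[C@]1(C)C(=O)OC3 | intermediate
35 | (4S,5R,10R)-11,14-dihydroxy-12-methoxy-7-oxoabieta-8,11,13-trien-19,20-olide | COc1c(O)c2c(c(O)c1C(C)C)C(=O)C[C@@H]1[C@]23CCC[C@]1(C)C(=O)OC3 | target

**Step count**

Total: 20 steps. Longest linear sequence: 17 steps (steps 1–6, then 10–20); the dienone branch (steps 7–9) joins at step 10.

**Steps most likely to fail, with fallbacks**

Step 10. The dienone may oligomerise or be attacked a second time by the acidic product, and the control of the enolate face in the ring closure may be insufficient. The fallback exchanges the roles of the two partners. Setting out from 12, a Knoevenagel condensation with purchased 3-(tert-butyldimethylsilyloxy)propanal (piperidine/AcOH, toluene) would give the 3-alkylidene benzofuranone F1. Acrolein 16 and the lithium enolate of methyl acetate (LDA, THF, −78 °C) would give methyl 3-hydroxypent-4-enoate F2, which chromic acid in acetone would oxidise to methyl 3-oxopent-4-enoate F3. Under the same type of bifunctional amine catalyst, the β-keto ester carbon of F3 (C4) should add to the alkylidene carbon of F1 (C5) to give the open Michael adduct F4, whose benzofuranone enolate then closes ring A onto the vinyl ketone (C1) in a 6-endo-trig addition. This comes back to the route at 21.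

Step 15. The borohydride may go on to reduce the hindered C19 ester or the newly formed lactone, or the reduction may stop early. The fallback divides the reduction between two reagents of different reach. Setting out from 26, DIBAL-H (1.1 equiv, CH2Cl2, −78 °C) should stop at the lactol F5. NaBH4 in MeOH, which does not reduce alkyl esters, would then reduce the ring-opened hydroxy aldehyde form of the lactol to 27, and acid-catalysed lactonisation as in step 15 returns to the route at 28.

Step 20. BCl3 may also cleave the hindered 12-methoxy group next to the freed C11 oxygen, or the electron-rich hydroquinone may be degraded during work-up. The fallback reaches the hydroquinone through the quinone oxidation level. Setting out from 34, hydrogenolysis (H2, Pd/C, EtOAc) would give the 11-phenol F6. PhI(OAc)2 in aqueous MeCN would oxidise this para-methoxyphenol with loss of the 14-methyl group to the 11,14-quinone F7; the 12-OMe is not para to the free hydroxyl and stays. Na2S2O4 (H2O/EtOAc) would then reduce the quinone, without touching the C7 ketone, and arrive at 35.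

**Further compounds**

F1 | step 10 | 3-[3-(tert-butyldimethylsilyloxy)propylidene]-6-isopropyl-5,7-dimethoxybenzofuran-2(3H)-one | O=C1Oc2c(OC)c(C(C)C)c(OC)cc2C1=CCCO[Si](C)(C)C(C)(C)C
F2 | step 10 | methyl 3-hydroxypent-4-enoate | C=CC(O)CC(=O)OC
F3 | step 10 | methyl 3-oxopent-4-enoate | C=CC(=O)CC(=O)OC
F4 | step 10 | methyl 2-[3-(tert-butyldimethylsilyloxy)-1-(6-isopropyl-5,7-dimethoxy-2-oxo-2,3-dihydrobenzofuran-3-yl)propyl]-3-oxopent-4-enoate | COC(=O)C(C(=O)C=C)C(CCO[Si](C)(C)C(C)(C)C)C1C(=O)Oc2c1cc(OC)c(C(C)C)c2OC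
F5 | step 15 | lactol of 26 (2'-hydroxy-2',3'-dihydrobenzofuran, mixture at the lactol carbon) | COc1c(C(C)C)c(OC)cc2c1OC(O)[C@@]23CCC[C@](C)(C(=O)OC)[C@@H]3CCO[Si](C)(C)C(C)(C)C
F6 | step 20 | (4S,5R,10R)-11-hydroxy-12,14-dimethoxy-7-oxoabieta-8,11,13-trien-19,20-olide | COc1c(O)c2c(c(OC)c1C(C)C)C(=O)C[C@@H]1[C@]23CCC[C@]1(C)C(=O)OC3
F7 | step 20 | (4S,5R,10R)-12-methoxy-7,11,14-trioxoabieta-8,12-dien-19,20-olide | CC(C)C1=C(OC)C(=O)C2=C(C1=O)C(=O)C[C@@H]1[C@]23CCC[C@]1(C)C(=O)OC3
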